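**Retrosynthetic overview**

- Locants: naphthalene C1 carries the 4-hydroxyphenyl ring C. C2 and C3 carry the 2,4-dihydroxybenzoyl groups (rings D and E), and C4 carries H. Ring A is the benzo ring with the 6,7-diol; ring B is C1–C4/C4a/C8a.
- Enabling feature: the two ketone carbons on the neighbouring ring-B atoms C2 and C3 stand in a 1,4-relation (O=C–C3–C2–C=O, the Stetter retron). C2 is flanked by the aryl-bearing C1, a former diaryl ketone carbon, and C4 bears only H.
- Key disconnection: the C3–C(=O) bond of the ring-E ketone (acyl anion of 2,4-dimethoxybenzaldehyde onto the central carbon of an allenyl ketone) together with C1=C2 (aldol condensation). C3/C4 are carried at the alkyne level, so loss of water alone makes ring B aromatic.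
- The open-chain precursor is cut at C4–C4a (Sonogashira coupling), at C2–C(=O) of the ring-D ketone (Barbier propargylation, then oxidation) and at C1–C8a (Friedel–Crafts acylation).
- Ring order: rings A, C, D and E are bought as benzene derivatives. Ring B is the only ring formed, in the key step. The seven phenols travel as methyl ethers and are freed last.

Key step: step 5

Assumption: the target has no stereocentre and rotation about its aryl–aryl and aryl–carbonyl axes is taken as free; carbinols 6 and 7 are used as racemates because their only stereocentre is erased in step 4.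

**Route**

Step 1
Reactants: 1 4-bromo-1,2-dimethoxybenzene; 2 4-methoxybenzoyl chloride
Product: 3 (2-bromo-4,5-dimethoxyphenyl)(4-methoxyphenyl)methanone
Conditions: AlCl3 (1.2 equiv), CH2Cl2, 0 °C to rt
Reagents that add atoms: none
Why: Friedel–Crafts acylation: in 1 the only free position para to a methoxy group is C5, next to bromine, so the acylium ion from 2 should enter there and place the ketone (future C1) ortho to the C–Br bond (future C4a), as in the usual acylations of 4-bromoveratrole.

Step 2
Reactants: 4 2,4-dimethoxybenzaldehyde; 5 3-bromoprop-1-yne (propargyl bromide)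
Product: 6 rac-1-(2,4-dimethoxyphenyl)but-3-yn-1-ol
Conditions: Zn dust, THF, 0 °C to rt; sat. aq NH4Cl work-up
Reagents that add atoms: none
Why: Barbier-type propargylation: the allenylzinc bromide formed from 5 adds to the aldehyde through an SE2' transition state and should give the homopropargylic alcohol; the new carbinol centre forms as a racemate and is erased in step 4.

Step 3
Reactants: 3 (2-bromo-4,5-dimethoxyphenyl)(4-methoxyphenyl)methanone; 6 rac-1-(2,4-dimethoxyphenyl)but-3-yn-1-ol
Product: 7 rac-1-(2,4-dimethoxyphenyl)-4-[4,5-dimethoxy-2-(4-methoxybenzoyl)phenyl]but-3-yn-1-ol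
Conditions: PdCl2(PPh3)2 (3 mol %), CuI (5 mol %), Et3N, THF, 60 °C, degassed
Reagents that add atoms: none
Why: Sonogashira coupling: the ortho ketone activates the C–Br bond towards oxidative addition to zerovalent palladium, and the free secondary alcohol, the aryl ethers and the diaryl ketone are inert under these conditions, so the stereocentre is untouched.

Step 4
Reactants: 7 rac-1-(2,4-dimethoxyphenyl)-4-[4,5-dimethoxy-2-(4-methoxybenzoyl)phenyl]but-3-yn-1-ol
Product: 8 1-(2,4-dimethoxyphenyl)-4-[4,5-dimethoxy-2-(4-methoxybenzoyl)phenyl]but-3-yn-1-one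
Conditions: Dess–Martin periodinane (1.2 equiv), CH2Cl2, 0 °C to rt
Reagents that add atoms: none
Why: Dess–Martin oxidation of a benzylic secondary alcohol under nearly neutral conditions, the usual way from homopropargylic alcohols to but-3-yn-1-ones; partial migration of the triple bond would do no harm, because the allenyl ketone is the next intermediate anyway.

Step 5
Reactants: 8 1-(2,4-dimethoxyphenyl)-4-[4,5-dimethoxy-2-(4-methoxybenzoyl)phenyl]but-3-yn-1-one; 4 2,4-dimethoxybenzaldehyde
Product: 12 [6,7-dimethoxy-1-(4-methoxyphenyl)naphthalene-2,3-diyl]bis[(2,4-dimethoxyphenyl)methanone], via allenyl ketone 9 (not isolated), via Stetter adduct 10 (not isolated), via aldol adduct 11 (not isolated)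
Conditions: 4 (2 equiv), 3-benzyl-5-(2-hydroxyethyl)-4-methylthiazolium chloride (20 mol %), DBU (50 mol %), dry 1,4-dioxane, 70 °C, slow addition of 8
Reagents that add atoms: none
Why: Proposed new method: the base moves the triple bond of 8 into the allenyl ketone 9, whose central carbon C3 is the beta-carbon of an enone; the Breslow enaminol formed from 4 and the thiazol-2-ylidene adds there (Stetter reaction, C3–C(=O) bond), and release of the carbene gives the 1,4-diketone 10. The closest known reaction types are the thiazolium-catalysed intermolecular Stetter reaction of aromatic aldehydes with chalcones, domino Stetter–aldol reactions, and the addition of soft nucleophiles to the beta-carbon of allenyl ketones generated in situ from but-3-yn-1-ones; new are the allenyl ketone as Stetter acceptor and the aromatising end. Ring B closes by a 6-(enolexo)-exo-trig aldol addition of the C2 enolate of 10 to the diaryl ketone carbon C1 (the carbocyclic counterpart of the Friedländer condensation of 2-aminobenzophenones), and E1cB loss of water from 11 makes the ring aromatic, which drains all the reversible steps before it. No stereocentre remains in 12; the C3=C4 geometry that closure needs (ring A cis to C2) is the kinetic one, since the nucleophile meets C3 from the side of the C4 hydrogen, and also the thermodynamic one of an alpha-substituted chalcone, and the C2 carbanion allows equilibration. Selectivity: 4 holds the only formyl group, so only one acyl anion can form and its benzoin dimerisation is reversible; conjugate polarity fixes the attack at C3; as long as C3 is sp-hybridised C2 cannot reach C1, so closure can only follow the C–C bond formation; and a second Stetter addition to the trisubstituted enone of 10 should be slower than the intramolecular aldol step.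

Step 6
Reactants: 12 [6,7-dimethoxy-1-(4-methoxyphenyl)naphthalene-2,3-diyl]bis[(2,4-dimethoxyphenyl)methanone]
Product: 13 [6,7-dihydroxy-1-(4-hydroxyphenyl)naphthalene-2,3-diyl]bis[(2,4-dihydroxyphenyl)methanone] (CNP0304576.0)
Conditions: BBr3 (14 equiv), CH2Cl2, −78 °C to rt, argon; ice-water
Reagents that add atoms: none
Why: Lewis-acid ether cleavage with BBr3: all seven aryl methyl ethers are cleaved by bromide attack on the boron-activated O–CH3 groups (the two ortho to the ketones fastest, by chelation), the diaryl ketones and the naphthalene are inert, and hydrolysis of the aryl borates frees the seven phenols.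

**Compound list**

1 | 4-bromo-1,2-dimethoxybenzene | COc1ccc(Br)cc1OC | starting material
2 | 4-methoxybenzoyl chloride | COc1ccc(cc1)C(=O)Cl | starting material
3 | (2-bromo-4,5-dimethoxyphenyl)(4-methoxyphenyl)methanone | COc1ccc(cc1)C(=O)c1cc(OC)c(OC)cc1Br | intermediate
4 | 2,4-dimethoxybenzaldehyde | COc1ccc(C=O)c(OC)c1 | starting material
5 | 3-bromoprop-1-yne (propargyl bromide) | C#CCBr | starting material
6 | rac-1-(2,4-dimethoxyphenyl)but-3-yn-1-ol | COc1ccc(C(O)CC#C)c(OC)c1 | intermediate
7 | rac-1-(2,4-dimethoxyphenyl)-4-[4,5-dimethoxy-2-(4-methoxybenzoyl)phenyl]but-3-yn-1-ol | COc1ccc(cc1)C(=O)c1cc(OC)c(OC)cc1C#CCC(O)c1ccc(OC)cc1OC | intermediate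
8 | 1-(2,4-dimethoxyphenyl)-4-[4,5-dimethoxy-2-(4-methoxybenzoyl)phenyl]but-3-yn-1-one | COc1ccc(cc1)C(=O)c1cc(OC)c(OC)cc1C#CCC(=O)c1ccc(OC)cc1OC | intermediate
9 | 1-(2,4-dimethoxyphenyl)-4-[4,5-dimethoxy-2-(4-methoxybenzoyl)phenyl]buta-2,3-dien-1-one (racemic allene, not isolated) | COc1ccc(cc1)C(=O)c1cc(OC)c(OC)cc1C=C=CC(=O)c1ccc(OC)cc1OC | intermediate
10 | (E)-1,4-bis(2,4-dimethoxyphenyl)-2-[4,5-dimethoxy-2-(4-methoxybenzoyl)benzylidene]butane-1,4-dione (not isolated) | COc1ccc(c(OC)c1)C(=O)/C(CC(=O)c1ccc(OC)cc1OC)=C/c1cc(OC)c(OC)cc1C(=O)c1ccc(OC)cc1 | intermediate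
11 | [1-hydroxy-6,7-dimethoxy-1-(4-methoxyphenyl)-1,2-dihydronaphthalene-2,3-diyl]bis[(2,4-dimethoxyphenyl)methanone] (racemic mixture of diastereomers, both centres erased on dehydration, not isolated) | COc1ccc(cc1)C1(O)C(C(=O)c2ccc(OC)cc2OC)C(C(=O)c2ccc(OC)cc2OC)=Cc2cc(OC)c(OC)cc21 | intermediate
12 | [6,7-dimethoxy-1-(4-methoxyphenyl)naphthalene-2,3-diyl]bis[(2,4-dimethoxyphenyl)methanone] | COc1ccc(cc1)-c1c(C(=O)c2ccc(OC)cc2OC)c(C(=O)c2ccc(OC)cc2OC)cc2cc(OC)c(OC)cc12 | intermediate
13 | [6,7-dihydroxy-1-(4-hydroxyphenyl)naphthalene-2,3-diyl]bis[(2,4-dihydroxyphenyl)methanone] (CNP0304576.0) | O=C(c1ccc(O)cc1O)c1cc2cc(O)c(O)cc2c(-c2ccc(O)cc2)c1C(=O)c1ccc(O)cc1O | target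

**Step count and risks**

Total step count: 6.
Longest linear sequence: 5 steps (1, 3, 4, 5, 6 or 2, 3, 4, 5, 6).

**Step 5 (proposed new method).**

What may go wrong:
- The carbene may be sequestered by conjugate addition to the allenyl ketone.
- The acyl anion equivalent may form slowly from the electron-rich, ortho-substituted aldehyde.
- The allenyl ketone may oligomerise or cycloisomerise under base before the C–C bond is made.
- The sequence may stall before the aldol attack on the electron-rich diaryl ketone.

The fallback uses known chemistry. It sets out from 4 and 3 and comes back to the route at 10, and through 11 at 12. The same C3–C(=O) bond is made on an open chain by a classical Stetter reaction.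

Commercial 2',4'-dimethoxyacetophenone is converted by a Mannich reaction (paraformaldehyde, Me2NH·HCl, EtOH, reflux) into 3-(dimethylamino)-1-(2,4-dimethoxyphenyl)propan-1-one hydrochloride F1. Under the Stetter conditions (the same thiazolium salt, Et3N, 1,4-dioxane, 80 °C) this releases 1-(2,4-dimethoxyphenyl)prop-2-en-1-one F2. F2 takes up 4 to give 1,4-bis(2,4-dimethoxyphenyl)butane-1,4-dione F3.

Bromide 3 is formylated (Pd(OAc)2, di(1-adamantyl)-n-butylphosphine, CO/H2, TMEDA, toluene, 100 °C) to 4,5-dimethoxy-2-(4-methoxybenzoyl)benzaldehyde F4.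

Base-mediated condensation of F3 with F4 (KOH, EtOH, reflux) is the reaction type that turns phthalaldehydes and 1,4-diaryl-1,4-butanediones into 2,3-diaroylnaphthalenes. It should first condense at the formyl group to give 10 and then close through 11 to 12. F3 is symmetric, so no regiochemical question arises.

**Step 6.**

What may go wrong:
- Cleavage of the seven ethers may stay incomplete once boron chelates of the ortho-hydroxy ketones precipitate.
- The ring-A catechol may oxidise in air during work-up.
- Acid may induce ring closure between the crowded aryl and aroyl groups.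

The fallback sets out from 12 and comes back at 13. It replaces electrophilic activation of the ether oxygens by nucleophilic attack at the methyl carbons under basic, acid-free conditions. Sodium dodecane-1-thiolate (from dodecane-1-thiol and NaH, large excess) is used in NMP at 130 °C under argon. The heptaphenolate is then acidified with degassed dilute HCl. No new isolated compound lies on this way.

**Step 3.**

What may go wrong: oxidative addition at the hindered, electron-rich C–Br bond beside the diaryl ketone may be slow. Copper-mediated oxidative homocoupling of the alkyne would then consume 6.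

The fallback sets out from 6 and comes back at 8. It changes the order of bond formation, so that the ring-C ketone is built after the alkyne is attached.

Alkyne 6 is coupled (PdCl2(PPh3)2, CuI, Et3N, 50 °C) with commercial 2-bromo-4,5-dimethoxybenzaldehyde, a less hindered and more activated bromide. This gives 2-[4-(2,4-dimethoxyphenyl)-4-hydroxybut-1-yn-1-yl]-4,5-dimethoxybenzaldehyde F5.

Addition of 4-methoxyphenylmagnesium bromide (2.2 equiv, THF, 0 °C) gives 1-(2,4-dimethoxyphenyl)-4-{2-[hydroxy(4-methoxyphenyl)methyl]-4,5-dimethoxyphenyl}but-3-yn-1-ol F6 as a mixture of diastereomers. Dess–Martin periodinane (2.5 equiv, CH2Cl2) then oxidises both carbinols at once to 8.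

**Further compounds**

F1 | step 5 | 3-(dimethylamino)-1-(2,4-dimethoxyphenyl)propan-1-one hydrochloride | CN(C)CCC(=O)c1ccc(OC)cc1OC.Cl
F2 | step 5 | 1-(2,4-dimethoxyphenyl)prop-2-en-1-one | C=CC(=O)c1ccc(OC)cc1OC
F3 | step 5 | 1,4-bis(2,4-dimethoxyphenyl)butane-1,4-dione | COc1ccc(C(=O)CCC(=O)c2ccc(OC)cc2OC)c(OC)c1
F4 | step 5 | 4,5-dimethoxy-2-(4-methoxybenzoyl)benzaldehyde | COc1ccc(cc1)C(=O)c1cc(OC)c(OC)cc1C=O
F0 | step 6 | none | none
F5 | step 3 | 2-[4-(2,4-dimethoxyphenyl)-4-hydroxybut-1-yn-1-yl]-4,5-dimethoxybenzaldehyde (racemic) | COc1ccc(C(O)CC#Cc2cc(OC)c(OC)cc2C=O)c(OC)c1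
F6 | step 3 | 1-(2,4-dimethoxyphenyl)-4-{2-[hydroxy(4-methoxyphenyl)methyl]-4,5-dimethoxyphenyl}but-3-yn-1-ol (mixture of diastereomers) | COc1ccc(cc1)C(O)c1cc(OC)c(OC)cc1C#CCC(O)c1ccc(OC)cc1OC
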